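Atoms carry cembrane numbers. The six-membered lactone ring is O, C16, C15, C1, C2, C3; the 14-membered ring is C1 to C14; C17 to C20 sit on C15, C4, C8 and C12.
Cuts, last bond first: C7–OOH (oxygen ene reaction on C7=C8), C15–C17 (enolate methylation), the hydrogens on C1 and C15 (conjugate reduction), then C1–C2 together with the lactone O–C16 bond, then C13–C14. This leaves farnesol (C2 to C13, C18 to C20), methyl acetoacetate (C14, C1, C15, C16) and MeI (C17).
Enabling feature: C1 is the bridgehead shared by the lactone ring and the 14-membered ring and lies β to C16, so one oxidation level up it is the ketone carbon of an acetoacetate and can be a Z-enol triflate. C2 is a bare CH2 beside the carbinol C3, so it can be the primary iodide of an iodohydrin. Joining them closes the carbocycle and places C3–OH next to the ester, so the lactone closes in the same flask.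
Forward order: the open chain is built in steps 1 to 10, both rings arise in step 11, and C1–H, C17 and the hydroperoxide follow in steps 12 to 14.
Stereochemistry: two Sharpless epoxidations with L-(+)-tartrate set C3/C4 and C11/C12 (C3 is inverted once by hydroxide). C1 comes from hydride delivery anti to the C3 substituent of the unsaturated lactone, C15 from methylation anti to C14, and C7 from singlet oxygen on the outer face of the ring alkene.

Key step: step 11

Assumption: singlet oxygen is taken to reach C7=C8 of 17 from the outer face of the macrocycle, and this face is taken to lead to 7R; farnesol is used as the pure 2E,6E isomer.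

Step 1
Reactants: 1 (2E,6E)-farnesol
Product: 2 (2S,3S)-2,3-epoxyfarnesol (epoxide on cembrane C3–C4)
Conditions: Ti(OiPr)4 (cat.), L-(+)-DET (cat.), t-BuOOH, 4 Å MS, CH2Cl2, −20 °C
Reagents that add atoms: tert-butyl hydroperoxide, CC(C)(C)OO
Why: Sharpless asymmetric epoxidation, in which only the alkene allylic to the free hydroxyl is bound to titanium, so the other two alkenes stay untouched and L-(+)-tartrate should set the S,S epoxide.

Step 2
Reactants: 2 (2S,3S)-2,3-epoxyfarnesol
Product: 3 (2R,3S,6E)-3,7,11-trimethyldodeca-6,10-diene-1,2,3-triol (cembrane 3R,4S)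
Conditions: NaOH (1 M), t-BuOH/H2O, 75 °C
Reagents that add atoms: water, O
Why: Payne rearrangement with hydroxide opening, in which both the route through the terminal epoxide and direct attack at C3 invert C3 once and keep the C4–O bond, so they should converge on the one anti triol.

Step 3
Reactants: 3 triol
Product: 4 1,2-bis(triethylsilyl) ether of 3 (C2–OTES, C3–OTES, tertiary C4–OH free)
Conditions: Et3SiCl (2.2 equiv), imidazole, CH2Cl2, 0 °C
Reagents that add atoms: chlorotriethylsilane, CC[Si](Cl)(CC)CC
Why: Silyl ether formation, in which the primary and secondary hydroxyls react far faster than the hindered tertiary one, which needs no protection in the later steps.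

Step 4
Reactants: 4 bis-silyl ether
Product: 5 (10E)-12-hydroxy derivative of 4 (allylic alcohol at cembrane C13, 11E)
Conditions: SeO2 (cat.), t-BuOOH, salicylic acid (cat.), CH2Cl2, 0 °C to rt
Reagents that add atoms: tert-butyl hydroperoxide, CC(C)(C)OO
Why: Selenium dioxide allylic oxidation (ene step, then [2,3]-sigmatropic shift), which prefers the terminal isopropylidene over the internal alkene and the methyl trans to the chain, so the E-allylic alcohol should form.

Step 5
Reactants: 5 allylic alcohol
Product: 6 (10S,11S)-10,11-epoxide of 5 (cembrane 11S,12S epoxy alcohol)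
Conditions: Ti(OiPr)4 (cat.), L-(+)-DET (cat.), t-BuOOH, 4 Å MS, CH2Cl2, −20 °C
Reagents that add atoms: tert-butyl hydroperoxide, CC(C)(C)OO
Why: Second Sharpless asymmetric epoxidation, in which the C13 hydroxyl directs oxygen to C11=C12 only, the isolated C7=C8 alkene is not engaged, and the same tartrate gives the same facial sense as in step 1.

Step 6
Reactants: 6 epoxy alcohol
Product: 7 primary iodide at C13 (geometry unchanged; 10S,11R by CIP in farnesane numbers)
Conditions: I2, PPh3, imidazole, THF/MeCN, 0 °C
Reagents that add atoms: iodine, II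
Why: Appel-type iodination through the alkoxyphosphonium salt, which acts only on the primary alcohol while the imidazole buffer protects the epoxide, the silyl ethers and the tertiary alcohol.

Step 7
Reactants: 7 epoxy iodide; 8 methyl acetoacetate
Product: 10 open-chain β-keto ester C16–C15–C1(=O)–C14 to C2 (3R 4S 11S 12S 7E), via acetoacetate dianion 9 (not isolated)
Conditions: 8, NaH then n-BuLi, THF, 0 °C; add 7, 0 °C to rt; aq NH4Cl
Reagents that add atoms: none
Why: Acetoacetate dianion (Weiler-type) alkylation, in which the more basic terminal carbanion alone attacks the primary iodide and forms C13–C14, with excess dianion absorbing the free C4–OH.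

Step 8
Reactants: 10 β-keto ester
Product: 11 Z-enol triflate at C1 (OTf cis to CO2Me)
Conditions: NaH (2.1 equiv), PhNTf2, THF, 0 °C
Reagents that add atoms: N-phenylbis(trifluoromethanesulfonimide), O=S(=O)(N(c1ccccc1)S(=O)(=O)C(F)(F)F)C(F)(F)F
Why: Enolate O-triflation, in which the sodium chelate between enolate oxygen and ester carbonyl fixes the geometry so that triflate and ester end up cis (Z).

Step 9
Reactants: 11 bis-silyl enol triflate
Product: 12 C2,C3,C4-triol enol triflate
Conditions: Et3N·3HF, THF, rt
Reagents that add atoms: none
Why: Fluoride desilylation under nearly neutral conditions, which should cleave both triethylsilyl ethers without touching the epoxide or the base-sensitive β-triflyloxy enoate.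

Step 10
Reactants: 12 triol enol triflate
Product: 13 iodohydrin enol triflate (C2–I, C3–OH, C4–OH; C3 is S by CIP, geometry unchanged)
Conditions: I2 (1.1 equiv), PPh3, imidazole, THF, −10 °C
Reagents that add atoms: iodine, II
Why: Selective Appel-type (Garegg–Samuelsson) iodination, in which the primary hydroxyl of the triol is activated and displaced much faster than the secondary and tertiary ones.

Step 11
Reactants: 13 iodohydrin enol triflate
Product: 15 bicyclic α,β-unsaturated δ-lactone (C1=C15; 3R 4S 11S 12S 7E), via macrocyclic hydroxy ester 14 (not isolated)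
Conditions: NiBr2(dme) (20 mol %), 4,4'-di-tert-butyl-2,2'-bipyridine, Mn powder, DMA, slow addition to about 1 mM, rt; then DMAP (cat.), 40 °C
Reagents that add atoms: none
Why: Zerovalent nickel (from NiBr2(dme), the bipyridine and Mn) inserts into the C1–O bond of the Z-enol triflate, Mn reduces the divalent alkenylnickel to the monovalent state, this centre abstracts iodine from C2, and the C2 radical recombines with the same nickel before reductive elimination from trivalent nickel forms C1–C2 with retention of alkene geometry. The closest known reaction type is the nickel-catalysed cross-electrophile coupling of alkenyl halides or triflates with primary alkyl iodides, which also accepts iodohydrins formed from terminal epoxides. The 14-membered carbocycle closes by contraction of a 15-membered nickelacycle, and because C2 ends up cis to the ester the C3 hydroxyl then closes the six-membered lactone by 6-exo-trig acyl substitution with loss of methanol. No stereocentre is made; C3, C4, C11 and C12 are spectators, and the bicyclic frame formed here later controls C1 and C15. The step needs ring closure to beat oligomerisation (slow addition, high dilution), radical capture to beat 6-exo attack on C7=C8 (iodine abstraction occurs at the nickel that already carries C1, so recombination is a cage event), and preference for the primary iodide over the trisubstituted epoxide, which is too hindered for nickel or iodide.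

Step 12
Reactants: 15 unsaturated lactone
Product: 16 saturated δ-lactone lacking C17 (1R,3R,4S,11S,12S,7E)
Conditions: Cu(OAc)2·H2O (5 mol %), 1,2-bis(diphenylphosphino)benzene, (EtO)2MeSiH, t-BuOH, toluene, rt; aq NH4F
Reagents that add atoms: none
Why: Copper hydride conjugate reduction (Stryker-type), which touches only the electron-poor C1=C15 bond and should deliver hydride to C1 anti to the C4 substituent on C3 (the usual trans-4,6 addition mode of 6-substituted 5,6-dihydropyran-2-ones), so C14 ends cis to C4 and C1 becomes R.

Step 13
Reactants: 16 saturated lactone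
Product: 17 (1R,3R,4S,11S,12S,15S,7E)-11,12-epoxy-4-hydroxycembr-7-en-16,3-olide
Conditions: LDA (2.2 equiv), THF/DMPU, −78 °C; MeI
Reagents that add atoms: iodomethane, CI
Why: Lactone enolate alkylation, in which the enolate (C4 alkoxide as bystander) should take MeI anti to the neighbouring C14 chain and give the trans, all-equatorial 15S lactone, which is also the thermodynamic epimer.

Step 14
Reactants: 17 parent lactone
Product: 18 target hydroperoxide (1R,3R,4S,7R,11S,12S,15S)
Conditions: O2, tetraphenylporphyrin (cat.), visible light, CH2Cl2, 0 °C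
Reagents that add atoms: dioxygen, O=O
Why: Schenck ene reaction, in which C7=C8 is the only alkene left, the cis effect steers hydrogen abstraction to the side that carries C19, oxygen should bind C7 on the outward face of the E-alkene held in the 14-membered ring, and the double bond moves to C8=C19.

Compound list
1 | (2E,6E)-farnesol | OC/C=C(\C)CC/C=C(\C)CCC=C(C)C | starting material
2 | (2S,3S)-2,3-epoxyfarnesol | OC[C@@H]1O[C@@]1(C)CC/C=C(\C)CCC=C(C)C | intermediate
3 | (2R,3S,6E)-3,7,11-trimethyldodeca-6,10-diene-1,2,3-triol | OC[C@@H](O)[C@@](C)(O)CC/C=C(\C)CCC=C(C)C | intermediate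
4 | 1,2-bis(triethylsilyl) ether of 3 | CC[Si](CC)(CC)OC[C@@H](O[Si](CC)(CC)CC)[C@@](C)(O)CC/C=C(\C)CCC=C(C)C | intermediate
5 | (10E)-12-hydroxy derivative of 4 | CC[Si](CC)(CC)OC[C@@H](O[Si](CC)(CC)CC)[C@@](C)(O)CC/C=C(\C)CC/C=C(\C)CO | intermediate
6 | (10S,11S)-10,11-epoxy alcohol | CC[Si](CC)(CC)OC[C@@H](O[Si](CC)(CC)CC)[C@@](C)(O)CC/C=C(\C)CC[C@@H]1O[C@@]1(C)CO | intermediate
7 | epoxy iodide | CC[Si](CC)(CC)OC[C@@H](O[Si](CC)(CC)CC)[C@@](C)(O)CC/C=C(\C)CC[C@@H]1O[C@@]1(C)CI | intermediate
8 | methyl acetoacetate | COC(=O)CC(C)=O | starting material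
9 | sodium lithium dianion of methyl acetoacetate | [Na+].[Li+].[CH2-]C(=O)[CH-]C(=O)OC | intermediate
10 | open-chain β-keto ester | CC[Si](CC)(CC)OC[C@@H](O[Si](CC)(CC)CC)[C@@](C)(O)CC/C=C(\C)CC[C@@H]1O[C@@]1(C)CCC(=O)CC(=O)OC | intermediate
11 | Z-enol triflate, bis-silyl ether | CC[Si](CC)(CC)OC[C@@H](O[Si](CC)(CC)CC)[C@@](C)(O)CC/C=C(\C)CC[C@@H]1O[C@@]1(C)CC/C(OS(=O)(=O)C(F)(F)F)=C/C(=O)OC | intermediate
12 | Z-enol triflate, free triol | OC[C@@H](O)[C@@](C)(O)CC/C=C(\C)CC[C@@H]1O[C@@]1(C)CC/C(OS(=O)(=O)C(F)(F)F)=C/C(=O)OC | intermediate
13 | iodohydrin Z-enol triflate | IC[C@@H](O)[C@@](C)(O)CC/C=C(\C)CC[C@@H]1O[C@@]1(C)CC/C(OS(=O)(=O)C(F)(F)F)=C/C(=O)OC | intermediate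
14 | 14-membered hydroxy ester (C2 cis to CO2Me) | C/C1=C\CC[C@](C)(O)[C@H](O)C/C(CC[C@]2(C)O[C@H]2CC1)=C\C(=O)OC | intermediate
15 | bicyclic α,β-unsaturated δ-lactone | C/C1=C\CC[C@](C)(O)[C@H]2CC(CC[C@]3(C)O[C@H]3CC1)=CC(=O)O2 | intermediate
16 | saturated δ-lactone without C17 | C/C1=C\CC[C@](C)(O)[C@H]2C[C@@H](CC[C@]3(C)O[C@H]3CC1)CC(=O)O2 | intermediate
17 | 11,12-epoxy-4-hydroxycembr-7-en-16,3-olide (15S) | C/C1=C\CC[C@](C)(O)[C@H]2C[C@@H](CC[C@]3(C)O[C@H]3CC1)[C@H](C)C(=O)O2 | intermediate
18 | target hydroperoxide | C=C1CC[C@@H]2O[C@@]2(C)CC[C@@H]2C[C@@H](OC(=O)[C@H]2C)[C@@](C)(O)CC[C@H]1OO | target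

Total step count: 14. Longest linear sequence: 14.

Steps most likely to fail

Step 11. Oligomerisation, premature reduction of the C2–I bond, escape of the C2 radical onto C7=C8, or loss of the Z geometry at alkenylnickel may outrun ring closure. The fallback replaces the reductive coupling with a redox-neutral, two-electron closure. It sets out from 13. Metal-free radical borylation (bis(catecholato)diboron, DMF, blue light) should give the catechol boronate F1, and pinacol with Et3N the pinacol boronate F2. An intramolecular Suzuki–Miyaura coupling (Pd(OAc)2, RuPhos, K3PO4, THF/H2O, high dilution, 60 °C), in which the C4 hydroxyl can form a five-membered borate that speeds transmetalation, should give 14. After lactonisation the route comes back at 15.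

Step 14. Poor facial selectivity at C7 and competing abstraction of a ring allylic hydrogen may erode the ene reaction. The fallback sets C7 by reagent control and substitution with inversion, setting out from 17. Photooxygenation in the presence of Ac2O, pyridine and DMAP takes the C7-epimeric hydroperoxides F3 on by Kornblum–DeLaMare dehydration to the cross-conjugated enone F4. Corey–Bakshi–Shibata reduction with the (R)-methyl oxazaborolidine and catecholborane should give the (7S)-allylic alcohol F5, and MsCl with Et3N at −40 °C the allylic mesylate F6. Displacement with anhydrous ethereal H2O2 at low temperature should invert C7, and the route comes back at 18.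

Step 7. Slow substitution at the hindered epoxy-carbinyl carbon, iodine–metal exchange with fragmentation of the epoxide, or attack on the epoxide may compete with alkylation. The fallback forms C13–C14 by olefination instead of substitution, setting out from 6. Dess–Martin periodinane with NaHCO3 should give the epoxy aldehyde F7. Horner–Wadsworth–Emmons reaction with the dianion of methyl 4-(diethoxyphosphoryl)-3-oxobutanoate (NaH, THF) should give the E-enone keto ester F8. Diimide (2-nitrobenzenesulfonylhydrazide, Et3N) should saturate the disubstituted C13=C14 bond faster than the trisubstituted C7=C8 bond, and the route comes back at 10.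

Further compounds
F1 | step 11 | catechol boronate at C2 | c1ccc2OB(C[C@@H](O)[C@@](C)(O)CC/C=C(\C)CC[C@@H]3O[C@@]3(C)CC/C(OS(=O)(=O)C(F)(F)F)=C/C(=O)OC)Oc2c1
F2 | step 11 | pinacol boronate at C2 | CC1(C)OB(C[C@@H](O)[C@@](C)(O)CC/C=C(\C)CC[C@@H]2O[C@@]2(C)CC/C(OS(=O)(=O)C(F)(F)F)=C/C(=O)OC)OC1(C)C
F3 | step 14 | C7-epimeric hydroperoxides | C=C1C(OO)CC[C@](C)(O)[C@H]2C[C@@H](CC[C@]3(C)O[C@H]3CC1)[C@H](C)C(=O)O2
F4 | step 14 | 7-oxo-8(19)-ene enone | C=C1C(=O)CC[C@](C)(O)[C@H]2C[C@@H](CC[C@]3(C)O[C@H]3CC1)[C@H](C)C(=O)O2
F5 | step 14 | (7S)-allylic alcohol | C=C1[C@@H](O)CC[C@](C)(O)[C@H]2C[C@@H](CC[C@]3(C)O[C@H]3CC1)[C@H](C)C(=O)O2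
F6 | step 14 | (7S)-allylic mesylate | C=C1[C@@H](OS(C)(=O)=O)CC[C@](C)(O)[C@H]2C[C@@H](CC[C@]3(C)O[C@H]3CC1)[C@H](C)C(=O)O2
F7 | step 7 | epoxy aldehyde at C13 | CC[Si](CC)(CC)OC[C@@H](O[Si](CC)(CC)CC)[C@@](C)(O)CC/C=C(\C)CC[C@@H]1O[C@@]1(C)C=O
F8 | step 7 | E-enone keto ester (C13=C14) | CC[Si](CC)(CC)OC[C@@H](O[Si](CC)(CC)CC)[C@@](C)(O)CC/C=C(\C)CC[C@@H]1O[C@@]1(C)/C=C/C(=O)CC(=O)OC
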